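**Strategy.** Each ring C holds a C4 carbonyl and a benzylic C2–O in a 1,3-relationship, and the two rings C share the C3–C3' bond about a twofold axis. Cutting O1–C2 and C4–C4a in both halves therefore leaves a 2,3-bis(α-oxybenzyl)succinic acid. This exists as the cis-fused bis-γ-lactone of the lignan type, with each C4 carboxyl masked by the benzylic oxygen of the other half. In the key step two ring A aryllithiums open both lactones (C4–C4a) and acid then closes both pyranones (O1–C2), so a furofurandione is turned inside out into the 3,3'-biflavanone. The C3/C3' configuration comes from an auxiliary-controlled oxidative enolate dimerisation.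

Key step: step 6

Remark: 1, 2 and 11 are taken as commercial. The centres that become C3/C3' are R in 6–8 and S in 10–16 only because the CIP priorities change, not the geometry. The target is the C2-symmetric trans,trans isomer (2R,3S,2'R,3'S).

Step 1
Reactants: 1 3-[4-(benzyloxy)phenyl]propanoic acid; 2 (S)-4-isopropyl-1,3-oxazolidin-2-one
Product: 4 (S)-3-{3-[4-(benzyloxy)phenyl]propanoyl}-4-isopropyl-1,3-oxazolidin-2-one, via mixed pivalic anhydride 3 (not isolated)
Conditions: PivCl, Et3N, THF, −20 °C; then 2, LiCl, −20 °C to rt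
Reagents that add atoms: none
Why: Mixed-anhydride N-acylation of the oxazolidinone (LiCl/Et3N activates the N–H), which attacks the less hindered arylpropanoyl carbonyl of 3; no stereocentre is formed.

Step 2
Reactants: 4 (two molecules)
Product: 6 (4S,4'S)-3,3'-{(2R,3R)-2,3-bis[4-(benzyloxy)benzyl]butanedioyl}bis(4-isopropyl-1,3-oxazolidin-2-one), via lithium enolate 5 (not isolated)
Conditions: LiN(iPr)2, THF, −78 °C; then CuCl2, DMF, −78 to 0 °C
Reagents that add atoms: none
Why: Oxidative enolate homocoupling, in which single-electron oxidation of the chelated lithium Z-enolate 5 by CuCl2 joins two α-carbons, each C–C terminus forming on the enolate face remote from the isopropyl group, so that the doubly matched (R,R) dimer (the later C3 and C3') should prevail over the meso isomer.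

Step 3
Reactants: 6
Product: 8 (2R,3R)-2,3-bis[4-(benzyloxy)benzyl]butanedioic acid, via bis(peroxy acid) 7 (not isolated)
Conditions: LiOH, H2O2, THF/H2O, 0 °C; then Na2SO3; then aq. HCl
Reagents that add atoms: hydrogen peroxide, OO
Why: Hydroperoxide cleavage of the N-acyl oxazolidinones at the exocyclic carbonyl, sulfite reduction of the peroxy acids and acidification free the diacid without enolising the α-centres, so (R,R) is retained and auxiliary 2 is recovered.

Step 4
Reactants: 8
Product: 10 (3S,3aS,6S,6aS)-3,6-bis[4-(benzyloxy)phenyl]tetrahydro-1H,3H-furo[3,4-c]furan-1,4-dione, via monolactone acid 9 (not isolated)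
Conditions: DDQ (2.4 equiv), 1,4-dioxane, 4 Å MS, 60 °C
Reagents that add atoms: none
Why: DDQ-mediated benzylic oxidative lactonisation, in which hydride abstraction at each CH2 para to the benzyloxy group gives an oxygen-stabilised benzylic cation that the carboxyl group of the other half captures 5-exo (its own carboxyl could only give a β-lactone), the (R,R) backbone allowing only the cis-fused bicycle and each new C–O stereocentre placing its aryl group on the convex face, trans to the neighbouring ring substituent.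

Step 5
Reactants: 11 4-bromobenzene-1,3-diol (4-bromoresorcinol)
Product: 12 1-bromo-2,4-bis(methoxymethoxy)benzene
Conditions: MOMCl, iPr2NEt, CH2Cl2, 0 °C to rt
Reagents that add atoms: chloromethyl methyl ether, COCCl
Why: Twofold O-alkylation of the phenols with the reactive α-chloro ether under amine base; no stereocentre is involved.

Step 6
Reactants: 10 (3S,3aS,6S,6aS)-3,6-bis[4-(benzyloxy)phenyl]tetrahydro-1H,3H-furo[3,4-c]furan-1,4-dione; 12 1-bromo-2,4-bis(methoxymethoxy)benzene (2.4 equiv)
Product: 15 (2R,2'R,3S,3'S)-2,2'-bis[4-(benzyloxy)phenyl]-7,7'-dihydroxy-[3,3'-bichromane]-4,4'-dione, via aryllithium 13 (not isolated), via diol diketone 14 (not isolated)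
Conditions: 12, n-BuLi, THF, −78 °C; then 10, −78 °C; then 3 M HCl in MeOH, −78 to 45 °C
Reagents that add atoms: none
Why: Bromine–lithium exchange gives aryllithium 13, which adds once to each γ-lactone carbonyl of 10 (nucleophilic acyl substitution that stops at the five-membered lactolate at −78 °C); this makes both C4–C4a bonds and turns the benzylic ester oxygens at C2 and C2' into the hydroxyl groups of diol diketone 14. Methanolic HCl then removes the four MOM groups and ionises the 4-benzyloxybenzylic C2–OH bonds to quinone-methide-like cations, which the freed ortho phenol O1 of the same half captures; the closest known reaction types are the aryllithium opening of lignan lactones and the acid cyclisation of 2'-hydroxy-β-hydroxydihydrochalcones to flavanones. Each pyranone ring closes in the 6-exo-trig mode, O1 adding to C2 whose cationic π-system lies outside the new ring. C3 and C3' are spectators and keep the configuration set in step 2, while C2 and C2' are re-formed under control of their C3 neighbours: closure through a half-chair with the aryl group and the C3 substituent both equatorial gives the 2,3-trans ring, and a cis ring can re-ionise and correct itself. The step needs one addition per lactone and O-capture of the cation instead of proton loss from C3 or attack by a ring carbon; the persistent lactolate, the six-membered reach of O1 and the acyl-deactivated ring A should secure this.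

Step 7
Reactants: 15
Product: 16 (2R,2'R,3S,3'S)-7,7'-dihydroxy-2,2'-bis(4-hydroxyphenyl)-[3,3'-bichromane]-4,4'-dione (CNP0231820.2)
Conditions: H2 (1 atm), 10% Pd/C, EtOAc/MeOH, rt
Reagents that add atoms: none
Why: Hydrogenolysis of the two benzyl aryl ethers over Pd/C under neutral conditions, in which the aryl ketones and the C2–O1 ethers react far more slowly and no stereocentre can epimerise.

**Compound list**

1 | 3-[4-(benzyloxy)phenyl]propanoic acid | OC(=O)CCc1ccc(OCc2ccccc2)cc1 | starting material
2 | (S)-4-isopropyl-1,3-oxazolidin-2-one | CC(C)[C@H]1COC(=O)N1 | starting material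
3 | 3-[4-(benzyloxy)phenyl]propanoic pivalic anhydride | CC(C)(C)C(=O)OC(=O)CCc1ccc(OCc2ccccc2)cc1 | intermediate (not isolated)
4 | (S)-3-{3-[4-(benzyloxy)phenyl]propanoyl}-4-isopropyl-1,3-oxazolidin-2-one | O=C(CCc1ccc(OCc2ccccc2)cc1)N1[C@@H](C(C)C)COC1=O | intermediate
5 | lithium (Z)-enolate of 4 | [Li]O/C(=C\Cc1ccc(OCc2ccccc2)cc1)N1[C@@H](C(C)C)COC1=O | intermediate (not isolated)
6 | (4S,4'S)-3,3'-{(2R,3R)-2,3-bis[4-(benzyloxy)benzyl]butanedioyl}bis(4-isopropyl-1,3-oxazolidin-2-one) | O=C(N1[C@@H](C(C)C)COC1=O)[C@H](Cc1ccc(OCc2ccccc2)cc1)[C@@H](Cc1ccc(OCc2ccccc2)cc1)C(=O)N1[C@@H](C(C)C)COC1=O | intermediate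
7 | (2R,3R)-2,3-bis[4-(benzyloxy)benzyl]butanediperoxoic acid | OOC(=O)[C@H](Cc1ccc(OCc2ccccc2)cc1)[C@@H](Cc1ccc(OCc2ccccc2)cc1)C(=O)OO | intermediate (not isolated)
8 | (2R,3R)-2,3-bis[4-(benzyloxy)benzyl]butanedioic acid | OC(=O)[C@H](Cc1ccc(OCc2ccccc2)cc1)[C@@H](Cc1ccc(OCc2ccccc2)cc1)C(=O)O | intermediate
9 | (2S,3S,4R)-2-[4-(benzyloxy)phenyl]-4-[4-(benzyloxy)benzyl]-5-oxotetrahydrofuran-3-carboxylic acid | O=C1O[C@H](c2ccc(OCc3ccccc3)cc2)[C@@H](C(=O)O)[C@H]1Cc1ccc(OCc2ccccc2)cc1 | intermediate (not isolated)
10 | (3S,3aS,6S,6aS)-3,6-bis[4-(benzyloxy)phenyl]tetrahydro-1H,3H-furo[3,4-c]furan-1,4-dione (cis-fused, both aryl groups on the convex face) | O=C1O[C@H](c3ccc(OCc4ccccc4)cc3)[C@H]2C(=O)O[C@H](c3ccc(OCc4ccccc4)cc3)[C@@H]12 | intermediate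
11 | 4-bromobenzene-1,3-diol | Oc1ccc(Br)c(O)c1 | starting material
12 | 1-bromo-2,4-bis(methoxymethoxy)benzene | COCOc1ccc(Br)c(OCOC)c1 | intermediate
13 | [2,4-bis(methoxymethoxy)phenyl]lithium | [Li]c1ccc(OCOC)cc1OCOC | intermediate (not isolated)
14 | (2S,3S)-2,3-bis{(S)-[4-(benzyloxy)phenyl](hydroxy)methyl}-1,4-bis[2,4-bis(methoxymethoxy)phenyl]butane-1,4-dione (open form of the bis-lactol) | O=C(c1ccc(OCOC)cc1OCOC)[C@H]([C@H](O)c1ccc(OCc2ccccc2)cc1)[C@@H]([C@H](O)c1ccc(OCc2ccccc2)cc1)C(=O)c1ccc(OCOC)cc1OCOC | intermediate (not isolated)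
15 | (2R,2'R,3S,3'S)-2,2'-bis[4-(benzyloxy)phenyl]-7,7'-dihydroxy-[3,3'-bichromane]-4,4'-dione | O=C1c2ccc(O)cc2O[C@@H](c2ccc(OCc3ccccc3)cc2)[C@@H]1[C@@H]1C(=O)c2ccc(O)cc2O[C@H]1c1ccc(OCc2ccccc2)cc1 | intermediate
16 | (2R,2'R,3S,3'S)-7,7'-dihydroxy-2,2'-bis(4-hydroxyphenyl)-[3,3'-bichromane]-4,4'-dione | O=C1c2ccc(O)cc2O[C@@H](c2ccc(O)cc2)[C@@H]1[C@@H]1C(=O)c2ccc(O)cc2O[C@H]1c1ccc(O)cc1 | target

**Step count.** Total: 7 steps. Longest linear sequence: 6 steps (1, 2, 3, 4, 6, 7); step 5 is a one-step side branch.

**Steps most likely to fail**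

Step 6. The acid stage may leak stereochemistry: proton loss from the benzylic cation to a chalcone, enolisation of the open 1,4-diketone, or Paal–Knorr closure to a furan would erase C3/C3'. In the first stage the aryllithium may deprotonate C3 of the lactone and trigger a Stobbe-type ring opening; adding CeCl3 would be a first remedy. The fallback makes O1–C2 by a stereospecific SN2 instead of a cation. It sets out from 10. The C,O-dilithio reagent lithium 2-lithio-5-methoxyphenolate F1 (from commercial 2-bromo-5-methoxyphenol and two equivalents of n-BuLi, Et2O/THF, −78 to 0 °C) is added to 10 at −78 °C. A neutral quench with aqueous NH4Cl allows isolation of the diol diketone with free ortho phenols, (2S,3S)-2,3-bis{(S)-[4-(benzyloxy)phenyl](hydroxy)methyl}-1,4-bis(2-hydroxy-4-methoxyphenyl)butane-1,4-dione F2. A twofold intramolecular Mitsunobu etherification (PPh3, DIAD, THF, 0 °C) then closes both pyranones with inversion at the (S)-carbinols. This should give (2R,2'R,3S,3'S)-2,2'-bis[4-(benzyloxy)phenyl]-7,7'-dimethoxy-[3,3'-bichromane]-4,4'-dione F3, in which 2R is set independently of C3. BBr3 (CH2Cl2, −78 to 0 °C) cleaves the methyl and benzyl ethers, and the route is rejoined at 16.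

Step 4. Hydride abstraction from a mono-alkoxy arene may be slow, and the cation may be lost by proton loss to a benzylidene succinate or by attack on the other aryl ring. The fallback functionalises the same C–H bonds by radical hydrogen transfer and sets out from 8. The diacid is converted into (2R,3R)-2,3-bis[4-(benzyloxy)benzyl]butanediamide F4 (ClCO2Et, Et3N; then NH3). PhI(OAc)2 and I2 under visible light generate amidyl radicals. The γ-carbon of each amide is the benzylic carbon of the other half, so 1,5-hydrogen transfer, iodine transfer and closure through the amide oxygen should give the bis(iminolactone) (3S,3aS,6S,6aS)-3,6-bis[4-(benzyloxy)phenyl]tetrahydro-1H,3H-furo[3,4-c]furan-1,4-diimine F5. Hydrolysis with dilute aqueous HCl comes back to the route at 10.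

Step 2. Facial discrimination in the coupling of two hindered enolates may be poor (meso dimer), and α-chlorination or self-condensation of the enolate may compete. The fallback drops the auxiliary and sets out from 1. Two equivalents of LiN(iPr)2 give the dilithium enediolate of 1 F6, and oxidation with I2 (THF, −78 °C to rt) couples it to a mixture of racemic (2R*,3R*)-2,3-bis[4-(benzyloxy)benzyl]butanedioic acid F7 (8 together with its enantiomer) and the meso diacid F8. The meso isomer is removed by crystallisation, and the racemate is resolved by preparative chromatography on a chiral stationary phase. The route is rejoined at 8.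

**Further compounds**

F1 | step 6 | lithium 2-lithio-5-methoxyphenolate | [Li]Oc1cc(OC)ccc1[Li]
F2 | step 6 | (2S,3S)-2,3-bis{(S)-[4-(benzyloxy)phenyl](hydroxy)methyl}-1,4-bis(2-hydroxy-4-methoxyphenyl)butane-1,4-dione | O=C(c1ccc(OC)cc1O)[C@H]([C@H](O)c1ccc(OCc2ccccc2)cc1)[C@@H]([C@H](O)c1ccc(OCc2ccccc2)cc1)C(=O)c1ccc(OC)cc1O
F3 | step 6 | (2R,2'R,3S,3'S)-2,2'-bis[4-(benzyloxy)phenyl]-7,7'-dimethoxy-[3,3'-bichromane]-4,4'-dione | O=C1c2ccc(OC)cc2O[C@@H](c2ccc(OCc3ccccc3)cc2)[C@@H]1[C@@H]1C(=O)c2ccc(OC)cc2O[C@H]1c1ccc(OCc2ccccc2)cc1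
F4 | step 4 | (2R,3R)-2,3-bis[4-(benzyloxy)benzyl]butanediamide | NC(=O)[C@H](Cc1ccc(OCc2ccccc2)cc1)[C@@H](Cc1ccc(OCc2ccccc2)cc1)C(N)=O
F5 | step 4 | (3S,3aS,6S,6aS)-3,6-bis[4-(benzyloxy)phenyl]tetrahydro-1H,3H-furo[3,4-c]furan-1,4-diimine | N=C1O[C@H](c3ccc(OCc4ccccc4)cc3)[C@H]2C(=N)O[C@H](c3ccc(OCc4ccccc4)cc3)[C@@H]12
F6 | step 2 | dilithium enediolate of 1 | [Li]OC(O[Li])=CCc1ccc(OCc2ccccc2)cc1
F7 | step 2 | racemic (2R*,3R*)-2,3-bis[4-(benzyloxy)benzyl]butanedioic acid (8 with its enantiomer; the (2S,3S) enantiomer is drawn) | OC(=O)[C@@H](Cc1ccc(OCc2ccccc2)cc1)[C@H](Cc1ccc(OCc2ccccc2)cc1)C(=O)O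
F8 | step 2 | meso-(2R,3S)-2,3-bis[4-(benzyloxy)benzyl]butanedioic acid | OC(=O)[C@H](Cc1ccc(OCc2ccccc2)cc1)[C@H](Cc1ccc(OCc2ccccc2)cc1)C(=O)O
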